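**Retrosynthetic overview**

1. Target 17 ⇐ C1–O bond by a late singlet-oxygen ene reaction on the 1(10)-alkene of angelate 15 ⇐ esterification of hydroxy lactone 12.
2. 12 ⇐ ten-membered carbocycle closed at C6–C7 by an intramolecular chromium Barbier allylation of epoxy aldehyde 10.
3. 10 ⇐ epoxide by Sharpless epoxidation (C–O, sets C4/C5) and oxidation of butenolide 8 ⇐ lactone ring closed by metathesis of ester 7.
4. 7 ⇐ key C8–O bond: enantioselective allylic C–H acyloxylation of trienol 5 with acid 6 (new) ⇐ 5 from neryl acetate 1 (SeO2 oxidation, bromide, allyl Grignard).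
5. Ring order: butenolide (lactone) → epoxide → ten-membered carbocycle; the exocyclic allylic alcohol is made last.

Assumption: germacrane numbering is used (C8 lactone carbinol, C6 angelate carbon, C4/C5 epoxide, C1 carbinol), the target is (1S,4R,5S,6S,7R,8S), and exo-face ene attack on the 1(10)-alkene is taken to give the 1S alcohol.

**Step 1**
Reactants: 1 neryl acetate
Product: 2 (2Z,6E)-8-hydroxy-3,7-dimethylocta-2,6-dien-1-yl acetate
Conditions: SeO2 (0.3 equiv), t-BuOOH (3 equiv), salicylic acid (0.1 equiv), CH2Cl2, 23 °C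
Reagents that add atoms: tert-butyl hydroperoxide, CC(C)(C)OO (terminal oxidant; the oxygen is relayed through catalytic SeO2, O=[Se]=O)
Why: Riley allylic oxidation (ene reaction then [2,3]-shift) is selective for the (E)-methyl group of the electron-rich terminal alkene, the alkene next to the acetate being deactivated.

**Step 2**
Reactants: 2 (2Z,6E)-8-hydroxy-3,7-dimethylocta-2,6-dien-1-yl acetate
Product: 3 (2Z,6E)-8-bromo-3,7-dimethylocta-2,6-dien-1-yl acetate
Conditions: CBr4, PPh3, CH2Cl2, −20 to 0 °C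
Reagents that add atoms: tetrabromomethane, BrC(Br)(Br)Br
Why: Appel bromination of the primary allylic alcohol proceeds by SN2 at low temperature without allylic shift or loss of alkene geometry.

**Step 3**
Reactants: 3 (2Z,6E)-8-bromo-3,7-dimethylocta-2,6-dien-1-yl acetate; 4 allylmagnesium bromide
Product: 5 (2Z,6E)-3,7-dimethylundeca-2,6,10-trien-1-ol
Conditions: 4 (3.5 equiv), THF, −78 to 0 °C; aq. NH4Cl
Reagents that add atoms: none
Why: Allyl–allyl SN2 coupling of the Grignard reagent at the primary allylic bromide keeps the (E)-alkene, and the excess reagent consumes the acetate, so the (Z)-allylic alcohol is freed in the same pot.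

**Step 4**
Reactants: 5 (2Z,6E)-3,7-dimethylundeca-2,6,10-trien-1-ol; 6 2-(bromomethyl)prop-2-enoic acid
Product: 7 (2Z,6E,9S)-1-hydroxy-3,7-dimethylundeca-2,6,10-trien-9-yl 2-(bromomethyl)prop-2-enoate
Conditions: Pd(OAc)2 (10 mol%), enantiopure tert-leucinol-derived aryl sulfoxide–oxazoline ligand (12 mol%, enantiomer chosen to give 9S), 2,6-dimethyl-1,4-benzoquinone (1.2 equiv), 6 (1.5 equiv), 4 Å MS, toluene, 45 °C
Reagents that add atoms: none
Why: Proposed new method: enantioselective intermolecular branched allylic C–H acyloxylation, in which divalent palladium held by the chiral sulfoxide–oxazoline cleaves one enantiotopic C8–H of the only monosubstituted alkene to give a π-allylpalladium carboxylate, and quinone-promoted inner-sphere C–O reductive elimination at the internal allyl terminus (trans to sulfur) forms the C8–O bond and sets C8 under ligand control; the closest known reactions are the racemic sulfoxide/Pd(OAc)2/benzoquinone branched allylic C–H esterification of terminal alkenes and the enantioselective intramolecular sulfoxide–oxazoline/palladium allylic C–H etherification.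

**Step 5**
Reactants: 7 (2Z,6E,9S)-1-hydroxy-3,7-dimethylundeca-2,6,10-trien-9-yl 2-(bromomethyl)prop-2-enoate
Product: 8 (5S)-3-(bromomethyl)-5-[(2E,6Z)-8-hydroxy-2,6-dimethylocta-2,6-dien-1-yl]furan-2(5H)-one
Conditions: second-generation Grubbs catalyst RuCl2(=CHPh)(PCy3)(H2IMes) (5 mol%), CH2Cl2 (0.01 M), 40 °C
Reagents that add atoms: none
Why: Ring-closing metathesis between the vinyl group and the 1,1-disubstituted acrylate closes the butenolide with loss of ethylene, while the trisubstituted chain alkenes are inert and C8 is untouched.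

**Step 6**
Reactants: 8 (5S)-3-(bromomethyl)-5-[(2E,6Z)-8-hydroxy-2,6-dimethylocta-2,6-dien-1-yl]furan-2(5H)-one
Product: 9 (5S)-3-(bromomethyl)-5-{(2E)-5-[(2R,3S)-3-(hydroxymethyl)-2-methyloxiran-2-yl]-2-methylpent-2-en-1-yl}furan-2(5H)-one
Conditions: Ti(OiPr)4 (20 mol%), L-(+)-diethyl tartrate (24 mol%), t-BuOOH (2 equiv), 4 Å MS, CH2Cl2, −20 °C
Reagents that add atoms: tert-butyl hydroperoxide, CC(C)(C)OO
Why: Katsuki–Sharpless asymmetric epoxidation acts only on the allylic alcohol, and the L-(+)-tartrate delivers oxygen to the face that gives the cis-epoxide with C4 R and C5 S (the (2S,3R)-epoxynerol sense).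

**Step 7**
Reactants: 9 (5S)-3-(bromomethyl)-5-{(2E)-5-[(2R,3S)-3-(hydroxymethyl)-2-methyloxiran-2-yl]-2-methylpent-2-en-1-yl}furan-2(5H)-one
Product: 10 (2R,3R)-3-{(3E)-5-[(2S)-4-(bromomethyl)-5-oxo-2,5-dihydrofuran-2-yl]-4-methylpent-3-en-1-yl}-3-methyloxirane-2-carbaldehyde
Conditions: Dess–Martin periodinane (1.3 equiv), pyridine, CH2Cl2, 0 to 23 °C
Reagents that add atoms: none
Why: Buffered Dess–Martin oxidation gives the epoxy aldehyde without opening the epoxide or touching the allylic bromide; the aldehyde is used at once.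

**Step 8**
Reactants: 10 (2R,3R)-3-{(3E)-5-[(2S)-4-(bromomethyl)-5-oxo-2,5-dihydrofuran-2-yl]-4-methylpent-3-en-1-yl}-3-methyloxirane-2-carbaldehyde
Product: 12 (4R,5S,6S,7S,8S)-4,5-epoxy-6-hydroxygermacra-1(10)E,11(13)-dien-12,8-olide, via allylchromium dichloride 11 (not isolated)
Conditions: CrCl2 (8 equiv), THF/DMF, 0.003 M, slow addition, 23 °C; aq. work-up
Reagents that add atoms: none
Why: In this intramolecular Nozaki–Hiyama (chromium Barbier) allylation the allylchromium adds through its γ-carbon C7 in a chair-like Zimmerman–Traxler transition state, where the ring-locked E-type allyl geometry gives the 6,7-anti pair, Felkin–Anh attack anti to the epoxide C–O gives 6S, and bond formation on the butenolide face opposite C9 gives the trans-fused lactone (C7 is S by CIP here only because C6 carries a free OH).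

**Step 9**
Reactants: 12 (4R,5S,6S,7S,8S)-4,5-epoxy-6-hydroxygermacra-1(10)E,11(13)-dien-12,8-olide; 13 angelic acid
Product: 15 (4R,5S,6S,7R,8S)-6-angeloyloxy-4,5-epoxygermacra-1(10)E,11(13)-dien-12,8-olide, via angelic 2,4,6-trichlorobenzoic anhydride 14 (not isolated)
Conditions: 13 (3 equiv), 2,4,6-trichlorobenzoyl chloride, Et3N, toluene, 23 °C; then 12, toluene, 75 °C
Reagents that add atoms: none
Why: Yamaguchi esterification through the mixed anhydride, run without a nucleophilic amine catalyst, acylates the hindered C6 alcohol while keeping the (Z)-geometry of the angelate.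

**Step 10**
Reactants: 15 (4R,5S,6S,7R,8S)-6-angeloyloxy-4,5-epoxygermacra-1(10)E,11(13)-dien-12,8-olide
Product: 17 (1S,4R,5S,6S,7R,8S)-6-angeloyloxy-4,5-epoxy-1-hydroxygermacra-10(14),11(13)-dien-12,8-olide, via C1 hydroperoxide 16 (not isolated)
Conditions: O2, visible light, tetraphenylporphyrin (cat.), CH2Cl2, −30 °C; then PPh3 (1.2 equiv), −30 to 23 °C
Reagents that add atoms: dioxygen, O=O
Why: In this Schenck ene reaction singlet oxygen attacks C1 of the only electron-rich alkene from its exposed outer face and takes a hydrogen from the C14 methyl group (cis effect, ring C–H bonds poorly aligned), which moves the alkene to C10=C14 and sets C1, and PPh3 reduces the hydroperoxide with retention.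

**Compound list**

1 | neryl acetate, (2Z)-3,7-dimethylocta-2,6-dien-1-yl acetate | CC(C)=CCC/C(C)=C\COC(C)=O | starting material
2 | (2Z,6E)-8-hydroxy-3,7-dimethylocta-2,6-dien-1-yl acetate | OC/C(C)=C/CC/C(C)=C\COC(C)=O | intermediate
3 | (2Z,6E)-8-bromo-3,7-dimethylocta-2,6-dien-1-yl acetate | BrC/C(C)=C/CC/C(C)=C\COC(C)=O | intermediate
4 | allylmagnesium bromide | C=CC[Mg]Br | starting material
5 | (2Z,6E)-3,7-dimethylundeca-2,6,10-trien-1-ol | C=CCC/C(C)=C/CC/C(C)=C\CO | intermediate
6 | 2-(bromomethyl)prop-2-enoic acid | C=C(CBr)C(=O)O | starting material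
7 | (2Z,6E,9S)-1-hydroxy-3,7-dimethylundeca-2,6,10-trien-9-yl 2-(bromomethyl)prop-2-enoate | C=C[C@@H](OC(=O)C(=C)CBr)C/C(C)=C/CC/C(C)=C\CO | intermediate
8 | (5S)-3-(bromomethyl)-5-[(2E,6Z)-8-hydroxy-2,6-dimethylocta-2,6-dien-1-yl]furan-2(5H)-one | O=C1O[C@@H](C/C(C)=C/CC/C(C)=C\CO)C=C1CBr | intermediate
9 | (5S)-3-(bromomethyl)-5-{(2E)-5-[(2R,3S)-3-(hydroxymethyl)-2-methyloxiran-2-yl]-2-methylpent-2-en-1-yl}furan-2(5H)-one | O=C1O[C@@H](C/C(C)=C/CC[C@@]2(C)O[C@H]2CO)C=C1CBr | intermediate
10 | (2R,3R)-3-{(3E)-5-[(2S)-4-(bromomethyl)-5-oxo-2,5-dihydrofuran-2-yl]-4-methylpent-3-en-1-yl}-3-methyloxirane-2-carbaldehyde | O=C1O[C@@H](C/C(C)=C/CC[C@@]2(C)O[C@H]2C=O)C=C1CBr | intermediate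
11 | allylchromium dichloride derived from 10 (CH2Br replaced by CH2CrCl2) | O=C1O[C@@H](C/C(C)=C/CC[C@@]2(C)O[C@H]2C=O)C=C1C[Cr](Cl)Cl | intermediate (not isolated)
12 | (4R,5S,6S,7S,8S)-4,5-epoxy-6-hydroxygermacra-1(10)E,11(13)-dien-12,8-olide | C=C1C(=O)O[C@H]2C/C(C)=C/CC[C@@]3(C)O[C@H]3[C@@H](O)[C@H]12 | intermediate
13 | angelic acid, (2Z)-2-methylbut-2-enoic acid | C/C=C(/C)C(=O)O | starting material
14 | angelic 2,4,6-trichlorobenzoic anhydride | C/C=C(/C)C(=O)OC(=O)c1c(Cl)cc(Cl)cc1Cl | intermediate (not isolated)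
15 | (4R,5S,6S,7R,8S)-6-angeloyloxy-4,5-epoxygermacra-1(10)E,11(13)-dien-12,8-olide | C=C1C(=O)O[C@H]2C/C(C)=C/CC[C@@]3(C)O[C@H]3[C@@H](OC(=O)/C(C)=C\C)[C@H]12 | intermediate
16 | (1S,4R,5S,6S,7R,8S)-6-angeloyloxy-4,5-epoxy-1-hydroperoxygermacra-10(14),11(13)-dien-12,8-olide | C=C1C(=O)O[C@H]2CC(=C)[C@@H](OO)CC[C@@]3(C)O[C@H]3[C@@H](OC(=O)/C(C)=C\C)[C@H]12 | intermediate (not isolated)
17 | (1S,4R,5S,6S,7R,8S)-6-angeloyloxy-4,5-epoxy-1-hydroxygermacra-10(14),11(13)-dien-12,8-olide (CNP0104965.1) | C=C1C(=O)O[C@H]2CC(=C)[C@@H](O)CC[C@@]3(C)O[C@H]3[C@@H](OC(=O)/C(C)=C\C)[C@H]12 | target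

**Step count and risks**

Total step count: 10. Longest linear sequence: 10 steps (1 → 17).

Three steps most likely to fail:

Step 4 (the new C–H acyloxylation). The risks are low enantioselectivity, diene formation by β-hydride elimination, oxidation of the free allylic alcohol, and side reactions of the allylic bromide of 6. The fallback uses only known chemistry, sets out from bromide 3 and comes back at ester 7. Copper-mediated coupling of 3 with propargyl alcohol (CuI, K2CO3, NaI, DMF) gives (2Z,6E)-11-hydroxy-3,7-dimethylundeca-2,6-dien-9-yn-1-yl acetate F1. Semihydrogenation over Pd/CaCO3 poisoned with Pb(OAc)2 and quinoline gives (2Z,6E,9Z)-11-hydroxy-3,7-dimethylundeca-2,6,9-trien-1-yl acetate F2. Cl3CCN with catalytic DBU gives the trichloroacetimidate F3. The known enantioselective SN2′ esterification of (Z)-allylic trichloroacetimidates with acid 6, catalysed by the chiral cobalt oxazoline palladacycle acetate dimer di-μ-acetato-bis[(η5-2-(4-isopropyl-4,5-dihydrooxazol-2-yl)cyclopentadienyl-C,N)(η4-tetraphenylcyclobutadiene)cobalt]dipalladium (CH2Cl2, 23 °C), gives (2Z,6E,9S)-1-acetoxy-3,7-dimethylundeca-2,6,10-trien-9-yl 2-(bromomethyl)prop-2-enoate F4. Lipase-catalysed transesterification (Candida antarctica lipase B, n-butanol, MTBE) then removes the primary acetate and returns 7.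

Step 8 (macrocyclisation). The risks are oligomerisation, cis ring fusion or the wrong C6 epimer, reduction of the epoxy aldehyde by divalent chromium, and lactone migration to O6. The fallback sets out from epoxy alcohol 9 and comes back at 12; it replaces the open-shell chromium reagent by a neutral, thermal allylboration through a closed boron chair. Copper-catalysed borylation of 9 (B2pin2, CuCl, LiOtBu, THF) gives the allyl pinacolboronate epoxy alcohol F5. Dess–Martin oxidation gives the boronate epoxy aldehyde F6. Heating F6 in dilute toluene (80 °C) closes the C6–C7 bond, and aqueous work-up gives 12.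

Step 10 (ene hydroxylation). The main risk is attack on the wrong face at C1, and also some 10-hydroperoxy-1(2)-ene. The fallback sets out from 15 and comes back at 17; C1 is then set by a reagent-controlled ketone reduction instead of by the facial selectivity of the ene step. Photooxygenation of 15 as in step 10 gives the 1R hydroperoxide F7, and PPh3 gives the 1R allylic alcohol F8. Dess–Martin oxidation gives the C1 enone F9. Reduction with the matching enantiomer of 2-methyl-CBS-oxazaborolidine and catecholborane (toluene, −78 °C) gives 17.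

**Further compounds**

F1 | step 4 | (2Z,6E)-11-hydroxy-3,7-dimethylundeca-2,6-dien-9-yn-1-yl acetate | OCC#CC/C(C)=C/CC/C(C)=C\COC(C)=O
F2 | step 4 | (2Z,6E,9Z)-11-hydroxy-3,7-dimethylundeca-2,6,9-trien-1-yl acetate | OC/C=C\C/C(C)=C/CC/C(C)=C\COC(C)=O
F3 | step 4 | (2Z,6E,9Z)-3,7-dimethyl-11-[(2,2,2-trichloroethanimidoyl)oxy]undeca-2,6,9-trien-1-yl acetate | N=C(OC/C=C\C/C(C)=C/CC/C(C)=C\COC(C)=O)C(Cl)(Cl)Cl
F4 | step 4 | (2Z,6E,9S)-1-acetoxy-3,7-dimethylundeca-2,6,10-trien-9-yl 2-(bromomethyl)prop-2-enoate | C=C[C@@H](OC(=O)C(=C)CBr)C/C(C)=C/CC/C(C)=C\COC(C)=O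
F5 | step 8 | (5S)-5-{(2E)-5-[(2R,3S)-3-(hydroxymethyl)-2-methyloxiran-2-yl]-2-methylpent-2-en-1-yl}-3-[(4,4,5,5-tetramethyl-1,3,2-dioxaborolan-2-yl)methyl]furan-2(5H)-one | O=C1O[C@@H](C/C(C)=C/CC[C@@]2(C)O[C@H]2CO)C=C1CB3OC(C)(C)C(C)(C)O3
F6 | step 8 | (2R,3R)-3-methyl-3-{(3E)-4-methyl-5-[(2S)-5-oxo-4-[(4,4,5,5-tetramethyl-1,3,2-dioxaborolan-2-yl)methyl]-2,5-dihydrofuran-2-yl]pent-3-en-1-yl}oxirane-2-carbaldehyde | O=C1O[C@@H](C/C(C)=C/CC[C@@]2(C)O[C@H]2C=O)C=C1CB3OC(C)(C)C(C)(C)O3
F7 | step 10 | (1R,4R,5S,6S,7R,8S)-6-angeloyloxy-4,5-epoxy-1-hydroperoxygermacra-10(14),11(13)-dien-12,8-olide | C=C1C(=O)O[C@H]2CC(=C)[C@H](OO)CC[C@@]3(C)O[C@H]3[C@@H](OC(=O)/C(C)=C\C)[C@H]12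
F8 | step 10 | (1R,4R,5S,6S,7R,8S)-6-angeloyloxy-4,5-epoxy-1-hydroxygermacra-10(14),11(13)-dien-12,8-olide | C=C1C(=O)O[C@H]2CC(=C)[C@H](O)CC[C@@]3(C)O[C@H]3[C@@H](OC(=O)/C(C)=C\C)[C@H]12
F9 | step 10 | (4R,5S,6S,7R,8S)-6-angeloyloxy-4,5-epoxy-1-oxogermacra-10(14),11(13)-dien-12,8-olide | C=C1C(=O)O[C@H]2CC(=C)C(=O)CC[C@@]3(C)O[C@H]3[C@@H](OC(=O)/C(C)=C\C)[C@H]12
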